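## Analysis of the target

The atoms are labelled as follows: the nine-membered ring is C1 (bearing the exocyclic CH2), C2, C3, C4 (C=O), C5 (CH3), C6, C7, C8 and C9; C10 and C11 complete the cyclobutane C8–C9–C10–C11; and the side chain is C12 (OAc), C13, C14=C15(CH3) and C16 (OAc). Target 36 is a bicyclo[7.2.0]undecane in which a cyclobutane is trans-fused along C8–C9 to a nine-membered carbocycle carrying a 1,1-disubstituted alkene at C1, a ketone at C4 and a methyl stereocentre at C5. It has five stereocentres, C5 (S), C8 (S), C9 (R), the quaternary C11 (S) and the carbinol C12 (S); on the four-membered ring C7 and C1 are trans, the C11 methyl lies on the face of C7 and C12 on the face of C1. C12 sits directly on the quaternary carbon and C5 is separated from the other centres by two methylenes, so neither can be relayed from the ring by simple substrate control. The side chain ends in a (Z)-trisubstituted allylic acetate with CH2OAc cis to the chain. Sensitive points are the two acetates (base, hydride, organometallics; the allylic one also zerovalent palladium), the C5 centre (epimerisable next to the ketone) and the keto-alkene pair in a medium ring, which invites transannular reactions under acid. The hard parts are the three contiguous cyclobutane stereocentres including the quaternary one, the nine-membered ring, and the order in which the incompatible functions are introduced. The structural feature on which the synthesis rests is that C8 and C9 each carry exactly one carbon outside the small ring (C7 and C1) and both can be carbonyl carbons, so that C8 and C9 are the two α-carbons of an adipic acid whose C3 is C11 and the ring bond C8–C9 joins them.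

## Retrosynthetic reasoning

**C4 ketone and acetates (36 ⇐ 35 ⇐ 34 ⇐ 33).** The ketone is formed last, by oxidation of carbinol 35, so that C5 never sits next to a carbonyl while bases, hydrides or organometallics are in use. Carbinol 35 comes from 4-methoxybenzyl ether 34, and both acetates are put on diol 33 in one operation. The forward steps must be neutral and mild.

**Side chain (33 ⇐ 32 ⇐ 31 ⇐ 30 ⇐ 29 ⇐ 28 ⇐ 27).** The C12–O and C16–O bonds and the (Z)-alkene are traced to one six-membered unsaturated lactone 32, where the ring enforces the cis relation of C13 and C16. Reduction gives diol 33 directly. Lactone 32 arises by ring-closing metathesis of methacrylate 31, made from homoallylic alcohol 30. Cutting C12–C13 leads to neopentyl aldehyde 29, from silyl ether 27 via alcohol 28. C12 is set by a reagent-controlled allylboration because the adjacent quaternary centre offers no dependable bias.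

**Nine-membered ring (27 ⇐ 25).** The ring is cut at C1–C2. Forward, an alkenyl triflate at C1 is coupled with a primary alkylborane at C2 (26, from the terminal alkene of 25). This one bond closes the ring and leaves the exocyclic methylene, so no separate methylenation next to a masked ketone is needed, and an sp2 carbon in the ring eases the medium-ring closure.

**Chain C2–C7 and C5 (25 ⇐ 24 ⇐ 23 ⇐ 22 ⇐ 21 ⇐ 20 ⇐ 19 ⇐ 16 + 18).** The triflate comes from methyl ketone 24, and that from the N-methoxy-N-methyl amide in 23. The vinyl carbinol (C2–C4) comes from aldehyde 21 (via 22), which is the oxidised form of alcohol 20. The C6–C7 bond is cut as an alkene (19), formed from aldehyde 16 and phosphonium salt 18. Salt 18 is one step from bromo alcohol 17 and brings C5 from the chiral pool. The alkene is then saturated without a metal catalyst to protect the allylic centres.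

**Telling C1 from C7 (16 ⇐ 15 ⇐ 14 ⇐ 13).** In bis-imide 13 the C7 acyl group stands next to the quaternary C11 and its cis methyl, while the C1 acyl group has only the C10 methylene beside it. A bulky acyl-transfer reagent should therefore take C1 first (giving 14). The remaining imide is then reduced (15) and oxidised (16).

**Cyclobutane (13 ⇐ 11 via 12).** The C8–C9 bond is cut between two carbons that are both α to carbonyl groups. Forward, dilithium bis-enolate 12 of adipoyl bis-imide 11 is oxidised so that the two nucleophilic carbons are joined. The ring and two stereocentres form in one step, directed by C11, which is already in place.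

**Acyclic precursor (11 ⇐ 9 + 10 ⇐ 7 ⇐ 6 ⇐ 4 + 5 ⇐ 3 ⇐ 2 ⇐ 1).** Bis-imide 11 is the double N-acylation product of two molecules of 10 with diacid 9. Diacid 9 comes from oxidative cleavage of the kinetic enol silane 7 of cyclohexanone 6 (through oxo acid 8). Cleaving the C1–C6 bond of the ring places the quaternary carbon at C3 of the adipic acid. C11 is set in 6 by catalytic asymmetric conjugate methylation of enone 4 with 5. Enone 4 is reached from dione 1 through triflate 2 and alcohol 3.

## Alternatives that were turned down

Alternative 1: The disconnection is C1–C2, as in the chosen endgame, but the nucleophile is a palladium homoenolate. Cyclopropanol triflate A2 would be treated with Pd(OAc)2, a bulky phosphine and Cs2CO3; opening of the cyclopropanol puts palladium on C2, and coupling with the C1 alkenyl triflate would give ketone A1 with ring, methylene and C4 carbonyl formed together.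
- For it: no protecting group or late oxidation is needed at C4. On that point it is about three steps shorter than the chosen endgame.
- Against it: the alkyl–palladium intermediate has acidic β-hydrogens at C3 next to the nascent ketone, and closure of a strained nine-membered ring is slow, so elimination to the enone is a serious competitor. The ketone is also released beside C5 in warm carbonate base, which risks epimerisation. The cyclopropanol must be carried through triflate formation.
- Comparison: this is an endgame only; it does not say how C8, C9 and C11 are made, and A2 would still need the cyclobutane. The chosen route closes the same bond with a primary alkylborane, keeps C4 as an ether, and spends its main step on the cyclobutane core.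

Alternative 2: Here the cyclobutane is made by ring expansion. Epoxy cyclopropanol A4 with BF3·OEt2 would open at C11, a cyclopropane bond would migrate (C8 to C11), and cyclobutanone A3 would result with C11 and C12 set.
- For it: the migration is stereospecific (inversion at C11, retention at C12), so the C11/C12 pair comes from one asymmetric epoxidation. This is stronger than the chosen route, which sets C12 late by reagent control.
- Against it: in A3 the carbonyl is at C10, which is a plain methylene in the target and would have to be removed. C8 and C9 are unsubstituted methylenes, so the two centres that carry the nine-membered ring are still missing. C9 is α to the ketone and can be alkylated, but C8 is β and next to the quaternary carbon; functionalising it would need cyclobutenone-type chemistry with uncertain facial control.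
- Comparison: many more steps for the core. The chosen coupling places both ring-bearing carbons on C8 and C9 as the ring forms.

Alternative 3: Here the ring comes from contraction. Diazo ketone A6 (from a C2-symmetric trans-3,4-disubstituted cyclopentanone) would undergo photochemical Wolff rearrangement in methanol, C10 migrating to C11, to give ester A5.
- For it: the symmetry removes any regiochemical question in diazo transfer, and the trans C8/C9 relation is fixed before the ring is made. On that relation it is more secure than the oxidative coupling, where it is set in the key step.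
- Against it: C11 emerges as a methine carrying the ester, so the methyl must be added by enolate alkylation. The electrophile would have to approach syn to the vicinal C8 arm to give the required methyl cis to C7; the inherent preference is anti. The two silyloxymethyl arms of A5 are identical, so C1 and C7 still have to be told apart, no better than in the chosen route.
- Comparison: the chosen strategy brings C11 in fully substituted and lets it direct the new centres, instead of installing it last against the substrate bias.

Key step: step 8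

Remarks on the chemistry:
- Compound names use the atom labels C1–C16 defined above, not von Baeyer numbering. In the cyclobutane names of 13–25 the ring locants 1, 2 and 3 are C9, C8 and C11.
- The C4 carbinol centre created in step 16 is carried as a mixture of epimers, because it becomes the ketone in step 29.
- Alkene 19 is drawn as the (Z)-isomer expected from a non-stabilised ylide; its geometry is removed in step 14.

## Route

Step 1
Reactants: 1 cyclohexane-1,3-dione
Product: 2 3-oxocyclohex-1-en-1-yl trifluoromethanesulfonate
Conditions: Tf2O, pyridine, CH2Cl2, −78 → 0 °C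
Reagents that add atoms: trifluoromethanesulfonic anhydride, O=S(=O)(OS(=O)(=O)C(F)(F)F)C(F)(F)F
Why: O-sulfonylation of the enol of a cyclic 1,3-diketone gives the β-triflyloxy enone; the symmetry of 1 removes any regiochemical question.

Step 2
Reactants: 2 3-oxocyclohex-1-en-1-yl trifluoromethanesulfonate
Product: 3 3-(hydroxymethyl)cyclohex-2-en-1-one
Conditions: Bu3SnCH2OH, Pd(PPh3)4 (5 mol %), LiCl, dioxane, 100 °C
Reagents that add atoms: (tributylstannyl)methanol, CCCC[Sn](CCCC)(CCCC)CO
Why: Stille coupling: zerovalent palladium inserts into the activated alkenyl triflate, the hydroxymethyl group is transferred from tin (chloride assists) and reductive elimination gives the allylic alcohol; hydroxymethylstannanes are established partners for alkenyl triflates.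

Step 3
Reactants: 3 3-(hydroxymethyl)cyclohex-2-en-1-one
Product: 4 3-[(triisopropylsilyloxy)methyl]cyclohex-2-en-1-one
Conditions: (i-Pr)3SiCl, imidazole, DMF, rt
Reagents that add atoms: chlorotriisopropylsilane, CC(C)[Si](Cl)(C(C)C)C(C)C
Why: Silylation of a primary allylic alcohol; the bulky ether masks the C12 oxygen through the organometallic and oxidative steps and later serves as the large group on C11.

Step 4
Reactants: 4 3-[(triisopropylsilyloxy)methyl]cyclohex-2-en-1-one; 5 trimethylaluminium
Product: 6 (S)-3-methyl-3-[(triisopropylsilyloxy)methyl]cyclohexan-1-one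
Conditions: Me3Al (1.5 equiv), Cu(O2CC4H3S) (copper thiophene-2-carboxylate, 5 mol %), chiral biaryl phosphoramidite of a bis(1-arylethyl)amine (10 mol %), Et2O, −30 °C; aq. NH4Cl
Reagents that add atoms: none
Why: Copper-catalysed asymmetric conjugate addition of an alane to a β-substituted cyclohexenone creates the quaternary centre C11; the ligand enantiomer is the one that delivers methyl to the Re face of C3 (CH2OSi > C2 > C4), and the silyloxy group is γ to the enolate carbon so it cannot be eliminated.

Step 5
Reactants: 6 (S)-3-methyl-3-[(triisopropylsilyloxy)methyl]cyclohexan-1-one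
Product: 7 (S)-5-methyl-5-[(triisopropylsilyloxy)methyl]-1-(trimethylsilyloxy)cyclohex-1-ene
Conditions: LiN(i-Pr)2 (1.1 equiv), THF, −78 °C; Me3SiCl, Et3N, −78 → 0 °C
Reagents that add atoms: chlorotrimethylsilane, C[Si](C)(C)Cl
Why: Kinetic deprotonation of a 3,3-disubstituted cyclohexanone occurs at C6, away from the neopentyl C2 methylene, and O-silylation fixes that enol ether; this regiochemistry decides that cleavage gives the 3,3- and not the 2,2-disubstituted adipic acid.

Step 6
Reactants: 7 (S)-5-methyl-5-[(triisopropylsilyloxy)methyl]-1-(trimethylsilyloxy)cyclohex-1-ene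
Product: 9 (S)-3-methyl-3-[(triisopropylsilyloxy)methyl]hexanedioic acid, via oxo acid 8 (not isolated)
Conditions: O3, CH2Cl2, −78 °C; Me2S, −78 °C → rt; then NaClO2, NaH2PO4, 2-methylbut-2-ene, t-BuOH/H2O, 0 °C → rt
Reagents that add atoms: ozone, [O-][O+]=O; sodium chlorite, [Na+].[O-]Cl=O
Why: Ozonolysis of the silyl enol ether cleaves the ring between the former carbonyl carbon and C6 to a silyl ester and an aldehyde (8 after desilylation), and Pinnick oxidation takes the aldehyde to the acid without touching the silyl ether or the quaternary centre.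

Step 7
Reactants: 9 (S)-3-methyl-3-[(triisopropylsilyloxy)methyl]hexanedioic acid; 10 oxazolidin-2-one (two equivalents, one for each carboxyl group)
Product: 11 3,3'-{(S)-3-methyl-3-[(triisopropylsilyloxy)methyl]hexanedioyl}bis(oxazolidin-2-one)
Conditions: t-BuCOCl (2.2 equiv), Et3N (4.5 equiv), THF, −20 °C; then 10 (2.4 equiv), LiCl, −20 °C → rt
Reagents that add atoms: oxazolidin-2-one (the second equivalent of 10), O=C1NCCO1
Why: Double N-acylation through the bis(pivalic mixed anhydride) with LiCl/Et3N activation of the oxazolidinone; attack occurs at the less hindered acyl carbon of each mixed anhydride, and two molecules of 10 are consumed, one at each acyl terminus.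

Step 8
Reactants: 11 3,3'-{(S)-3-methyl-3-[(triisopropylsilyloxy)methyl]hexanedioyl}bis(oxazolidin-2-one)
Product: 13 3,3'-{[(1R,2S,3S)-3-methyl-3-[(triisopropylsilyloxy)methyl]cyclobutane-1,2-diyl]dicarbonyl}bis(oxazolidin-2-one), via dilithium bis-enolate 12 (not isolated)
Conditions: LiN(i-Pr)2 (2.3 equiv), THF, −78 °C, slow inverse addition of 11; then CuCl2 (2.5 equiv) in DMF, −78 → 0 °C, 0.01 M
Reagents that add atoms: none
Why: This is the key step; slow addition of 11 to excess amide base at −78 °C gives bis-enolate 12 before a mono-enolate can attack the other imide. CuCl2 (divalent copper) removes one electron from one enolate; the α-carbonyl radical (or its copper-bound equivalent) bonds to the carbon of the second enolate and a second CuCl2 oxidises the resulting radical anion, so C8–C9 forms while two CuCl2 become CuCl (monovalent copper). The closest known reaction type is the intramolecular oxidative coupling of dienolates of adipic diesters and bis-imides to trans-cyclobutane-1,2-dicarbonyl compounds. The ring closes in the 4-exo-trig mode, helped by the geminal substitution at C11, which compresses the chain. At C8 and C9 the two imides avoid each other and end trans; because both centres are α to imides, any cis isomer can be equilibrated with DBU. The C8 acyl group avoids the large CH2OSi(i-Pr)3 group on C11 and ends on the methyl face, so the absolute configuration of both new centres (C8 S and C9 R) derives from C11 alone. The step needs ring closure over intermolecular coupling (high dilution), coupling over Dieckmann condensation (complete double deprotonation at low temperature) and over α-chlorination (oxidant added as a solution to the cold enolate).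

Step 9
Reactants: 13 cyclobutane bis-imide
Product: 14 (1R,2S,3S)-N-methoxy-N,3-dimethyl-2-(2-oxooxazolidine-3-carbonyl)-3-[(triisopropylsilyloxy)methyl]cyclobutane-1-carboxamide (N-methoxy-N-methyl amide at C1 and imide at C7)
Conditions: MeNH(OMe)·HCl (1.2 equiv), Me3Al (1.2 equiv), CH2Cl2, −20 → 0 °C; aq. KNaC4H4O6
Reagents that add atoms: N,O-dimethylhydroxylamine hydrochloride, CNOC.Cl
Why: Aluminium-amide transamidation of an N-acyl oxazolidinone; the C1 acyl group on C9 has only the C10 methylene beside it, whereas the C7 acyl group on C8 is flanked by the quaternary C11 and its cis methyl, so one equivalent of the bulky reagent at low temperature should take C1.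

Step 10
Reactants: 14 C1 amide, C7 imide
Product: 15 (1R,2S,3S)-2-(hydroxymethyl)-N-methoxy-N,3-dimethyl-3-[(triisopropylsilyloxy)methyl]cyclobutane-1-carboxamide
Conditions: LiBH4 (1.5 equiv), MeOH (1.5 equiv), THF, 0 °C
Reagents that add atoms: none
Why: Borohydride reduction of the activated imide to the primary alcohol proceeds at 0 °C, where the tertiary N-methoxy amide is not reduced; no enolisation is involved, so C8 is untouched.

Step 11
Reactants: 15 C7 alcohol
Product: 16 (1R,2S,3S)-2-formyl-N-methoxy-N,3-dimethyl-3-[(triisopropylsilyloxy)methyl]cyclobutane-1-carboxamide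
Conditions: Dess–Martin periodinane, NaHCO3, CH2Cl2, 0 °C → rt
Reagents that add atoms: none
Why: Dess–Martin oxidation under buffered conditions gives the aldehyde without epimerising C8, which already has the favoured trans arrangement.

Step 12
Reactants: 17 (R)-3-bromo-2-methylpropan-1-ol
Product: 18 (R)-(3-hydroxy-2-methylpropyl)triphenylphosphonium bromide
Conditions: PPh3, MeCN, reflux
Reagents that add atoms: triphenylphosphine, c1ccc(cc1)P(c1ccccc1)c1ccccc1
Why: SN2 quaternisation of the phosphine by a primary bromide; the stereocentre is β to the reacting carbon and is not affected.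

Step 13
Reactants: 16 C7 aldehyde; 18 phosphonium salt
Product: 19 (1R,2S,3S)-2-[(1Z,3S)-4-hydroxy-3-methylbut-1-en-1-yl]-N-methoxy-N,3-dimethyl-3-[(triisopropylsilyloxy)methyl]cyclobutane-1-carboxamide
Conditions: 18 (1.6 equiv), KN(SiMe3)2 (3.2 equiv), THF, −78 → 0 °C; then 16, −78 °C → rt
Reagents that add atoms: none
Why: Wittig olefination with a γ-oxido ylide (one equivalent of base for the hydroxyl, one for the ylide) joins C6 to C7; the aldehyde reacts far faster than the N-methoxy amide, the alkene geometry is irrelevant, and C5 arrives with its configuration from the chiral pool.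

Step 14
Reactants: 19 alkenol
Product: 20 (1R,2S,3S)-2-[(3S)-4-hydroxy-3-methylbutyl]-N-methoxy-N,3-dimethyl-3-[(triisopropylsilyloxy)methyl]cyclobutane-1-carboxamide
Conditions: TsNHNH2 (excess, in portions), NaOAc, THF/H2O, reflux
Reagents that add atoms: none
Why: Diimide reduction transfers H2 to the 1,2-disubstituted alkene in a concerted syn process without a metal hydride, so double-bond migration cannot scramble the allylic centres C5 and C8, and the N–O bond survives.

Step 15
Reactants: 20 saturated alcohol
Product: 21 (1R,2S,3S)-N-methoxy-N,3-dimethyl-2-[(3S)-3-methyl-4-oxobutyl]-3-[(triisopropylsilyloxy)methyl]cyclobutane-1-carboxamide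
Conditions: Dess–Martin periodinane, NaHCO3, CH2Cl2, 0 °C; used at once
Reagents that add atoms: none
Why: Dess–Martin oxidation of the primary alcohol to the α-methyl aldehyde; buffered conditions and immediate use avoid epimerisation at C5.

Step 16
Reactants: 21 C4 aldehyde
Product: 22 (1R,2S,3S)-2-[(3S)-4-hydroxy-3-methylhex-5-en-1-yl]-N-methoxy-N,3-dimethyl-3-[(triisopropylsilyloxy)methyl]cyclobutane-1-carboxamide (mixture of C4 epimers)
Conditions: CH2=CHMgBr (1.2 equiv), THF, −78 °C; aq. NH4Cl
Reagents that add atoms: vinylmagnesium bromide, C=C[Mg]Br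
Why: Grignard addition to the aldehyde at −78 °C, where the N-methoxy-N-methyl amide is inert; the new C4 centre is not controlled, which is of no consequence because C4 ends as the ketone.

Step 17
Reactants: 22 allylic alcohol
Product: 23 4-methoxybenzyl ether of 22 (C4 epimers)
Conditions: NaH, 4-MeOC6H4CH2Cl, Bu4NI (cat.), THF/DMF, 0 °C → rt
Reagents that add atoms: 4-methoxybenzyl chloride, COc1ccc(CCl)cc1
Why: Williamson etherification of the secondary alkoxide; this ether withstands Grignard reagents, amide bases, boranes, fluoride and hydride, and is removed at the end under neutral oxidative conditions that spare acetates and alkenes.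

Step 18
Reactants: 23 ether amide
Product: 24 1-{(1R,2S,3S)-2-[(3S)-4-(4-methoxybenzyloxy)-3-methylhex-5-en-1-yl]-3-methyl-3-[(triisopropylsilyloxy)methyl]cyclobutyl}ethan-1-one
Conditions: MeMgBr (3 equiv), THF, 0 °C; aq. NH4Cl
Reagents that add atoms: methylmagnesium bromide, C[Mg]Br
Why: Weinreb ketone synthesis: the chelated tetrahedral magnesium adduct resists a second addition and collapses to the methyl ketone on work-up.

Step 19
Reactants: 24 methyl ketone
Product: 25 1-{(1R,2S,3S)-2-[(3S)-4-(4-methoxybenzyloxy)-3-methylhex-5-en-1-yl]-3-methyl-3-[(triisopropylsilyloxy)methyl]cyclobutyl}ethenyl trifluoromethanesulfonate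
Conditions: KN(SiMe3)2 (1.05 equiv), THF, −78 °C; PhNTf2, −78 → −20 °C
Reagents that add atoms: N-phenylbis(trifluoromethanesulfonimide), O=S(=O)(N(c1ccccc1)S(=O)(=O)C(F)(F)F)C(F)(F)F
Why: Kinetic deprotonation occurs at the methyl group (the ring methine at C9 is hindered and would give a strained cyclobutylidene enolate) and O-sulfonylation gives the 1,1-disubstituted alkenyl triflate; one equivalent of base at low temperature avoids epimerisation at C9 and elimination to the alkyne.

Step 20
Reactants: 25 alkenyl triflate
Product: 27 (5S,8S,9R,11S)-4-(4-methoxybenzyloxy)-5,11-dimethyl-1-methylidene-11-[(triisopropylsilyloxy)methyl]bicyclo[7.2.0]undecane (C4 epimers), via alkylborane 26 (not isolated)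
Conditions: 9-BBN, THF, 0 °C → rt; then syringe-pump addition to PdCl2(dppf) (15 mol %), AsPh3, Cs2CO3, DMF/THF/H2O, 50 °C, 0.002 M
Reagents that add atoms: none
Why: The borane adds to the monosubstituted alkene with boron on C2 (the electron-poor 1,1-disubstituted alkenyl triflate is left), and intramolecular B-alkyl Suzuki–Miyaura coupling (oxidative addition of zerovalent palladium into C1–OTf, base-assisted transfer of the primary alkyl group, reductive elimination) forms C1–C2, closing the nine-membered ring and leaving the exocyclic methylene; high dilution favours ring closure and the C4 oxygen is γ to boron, so it cannot be eliminated.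

Step 21
Reactants: 27 bicyclic silyl ether
Product: 28 [(5S,8S,9R,11S)-4-(4-methoxybenzyloxy)-5,11-dimethyl-1-methylidenebicyclo[7.2.0]undecan-11-yl]methanol
Conditions: Bu4NF, THF, rt → 45 °C
Reagents that add atoms: none
Why: Fluoride cleavage of the silyl ether; the benzyl-type ether and the alkene are unaffected.

Step 22
Reactants: 28 C12 alcohol
Product: 29 (5S,8S,9R,11S)-4-(4-methoxybenzyloxy)-5,11-dimethyl-1-methylidenebicyclo[7.2.0]undecane-11-carbaldehyde
Conditions: Dess–Martin periodinane, NaHCO3, CH2Cl2, rt
Reagents that add atoms: none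
Why: Dess–Martin oxidation of a neopentyl alcohol to an aldehyde that has no α-hydrogen and cannot epimerise.

Step 23
Reactants: 29 C12 aldehyde
Product: 30 (1S)-1-[(5S,8S,9R,11S)-4-(4-methoxybenzyloxy)-5,11-dimethyl-1-methylidenebicyclo[7.2.0]undecan-11-yl]but-3-en-1-ol
Conditions: (−)-Ipc2BOMe (from (+)-α-pinene), CH2=CHCH2MgBr, Et2O, −78 °C → rt; then 29, −78 °C; NaOH, H2O2
Reagents that add atoms: allylmagnesium bromide (allyl group relayed through boron), C=CC[Mg]Br
Why: Brown allylation through a chair-like six-membered transition state; the reagent derived from (+)-α-pinene adds to the Si face of aldehydes, which for an aldehyde on a fully substituted carbon (pivalaldehyde model) gives the (S)-carbinol, and reagent control overrides the weak bias of the neighbouring quaternary centre.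

Step 24
Reactants: 30 homoallylic alcohol
Product: 31 methacrylate ester of 30
Conditions: CH2=C(CH3)COCl, Et3N, DMAP, CH2Cl2, 0 °C → rt
Reagents that add atoms: methacryloyl chloride, C=C(C)C(=O)Cl
Why: DMAP-catalysed acylation of the hindered secondary alcohol through the acylpyridinium ion.

Step 25
Reactants: 31 methacrylate
Product: 32 (6S)-6-[(5S,8S,9R,11S)-4-(4-methoxybenzyloxy)-5,11-dimethyl-1-methylidenebicyclo[7.2.0]undecan-11-yl]-3-methyl-5,6-dihydro-2H-pyran-2-one
Conditions: second-generation Grubbs catalyst (H2IMes)(PCy3)Cl2Ru=CHPh (5–10 mol %), toluene, 80 °C, 0.005 M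
Reagents that add atoms: none
Why: Ring-closing metathesis of the terminal vinyl group with the methacrylate alkene gives the six-membered unsaturated lactone, in which the ring holds C16 cis to C13 (the (Z) geometry of the side chain); the hindered 1,1-disubstituted ring methylene does not compete with six-ring closure.

Step 26
Reactants: 32 unsaturated lactone
Product: 33 (2Z,5S)-5-[(5S,8S,9R,11S)-4-(4-methoxybenzyloxy)-5,11-dimethyl-1-methylidenebicyclo[7.2.0]undecan-11-yl]-2-methylpent-2-ene-1,5-diol
Conditions: i-Bu2AlH (5 equiv), CH2Cl2, −78 → 0 °C; aq. KNaC4H4O6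
Reagents that add atoms: none
Why: Excess aluminium hydride reduces the lactone through the lactol stage to the diol by 1,2-addition; the trisubstituted alkene keeps its cis geometry and both hydroxyls (C12, C16) are released together.

Step 27
Reactants: 33 diol
Product: 34 diacetate of 33 (C12 and C16 acetates, C4 4-methoxybenzyl ether)
Conditions: Ac2O (3 equiv), pyridine, DMAP (cat.), CH2Cl2, rt
Reagents that add atoms: acetic anhydride, CC(=O)OC(C)=O
Why: DMAP-catalysed acetylation of the primary allylic and the hindered secondary alcohol; C4 stays masked, so only the two required acetates form.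

Step 28
Reactants: 34 diacetate ether
Product: 35 (1S,3Z)-1-[(5S,8S,9R,11S)-4-hydroxy-5,11-dimethyl-1-methylidenebicyclo[7.2.0]undecan-11-yl]-4-methylpent-3-ene-1,5-diyl diacetate (C4 epimers)
Conditions: DDQ, CH2Cl2/pH 7 buffer, 0 °C → rt
Reagents that add atoms: none
Why: Oxidative cleavage of the 4-methoxybenzyl ether: DDQ abstracts hydride from the electron-rich benzylic position and water hydrolyses the oxocarbenium ion; acetates and alkenes are not touched.

Step 29
Reactants: 35 C4 alcohol
Product: 36 target, (1S,3Z)-1-[(5S,8S,9R,11S)-5,11-dimethyl-1-methylidene-4-oxobicyclo[7.2.0]undecan-11-yl]-4-methylpent-3-ene-1,5-diyl diacetate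
Conditions: Dess–Martin periodinane, NaHCO3, CH2Cl2, 0 °C → rt
Reagents that add atoms: none
Why: Dess–Martin oxidation as the last step, buffered, so that the epimerisable C5 centre and the transannularly reactive keto-alkene never meet base or acid; both C4 epimers converge to the ketone.

## Compound list

1 | cyclohexane-1,3-dione | O=C1CCCC(=O)C1 | starting material
2 | 3-oxocyclohex-1-en-1-yl trifluoromethanesulfonate | O=C1C=C(OS(=O)(=O)C(F)(F)F)CCC1 | intermediate
3 | 3-(hydroxymethyl)cyclohex-2-en-1-one | O=C1C=C(CO)CCC1 | intermediate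
4 | 3-[(triisopropylsilyloxy)methyl]cyclohex-2-en-1-one | O=C1C=C(CO[Si](C(C)C)(C(C)C)C(C)C)CCC1 | intermediate
5 | trimethylaluminium | C[Al](C)C | starting material
6 | (S)-3-methyl-3-[(triisopropylsilyloxy)methyl]cyclohexan-1-one | O=C1C[C@@](C)(CO[Si](C(C)C)(C(C)C)C(C)C)CCC1 | intermediate
7 | (S)-5-methyl-5-[(triisopropylsilyloxy)methyl]-1-(trimethylsilyloxy)cyclohex-1-ene | C[Si](C)(C)OC1=CCC[C@](C)(CO[Si](C(C)C)(C(C)C)C(C)C)C1 | intermediate
8 | (S)-3-methyl-6-oxo-3-[(triisopropylsilyloxy)methyl]hexanoic acid | O=CCC[C@](C)(CO[Si](C(C)C)(C(C)C)C(C)C)CC(=O)O | intermediate (not isolated)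
9 | (S)-3-methyl-3-[(triisopropylsilyloxy)methyl]hexanedioic acid | OC(=O)CC[C@](C)(CO[Si](C(C)C)(C(C)C)C(C)C)CC(=O)O | intermediate
10 | oxazolidin-2-one | O=C1NCCO1 | starting material
11 | 3,3'-{(S)-3-methyl-3-[(triisopropylsilyloxy)methyl]hexanedioyl}bis(oxazolidin-2-one) | O=C1OCCN1C(=O)C[C@@](C)(CO[Si](C(C)C)(C(C)C)C(C)C)CCC(=O)N2CCOC2=O | intermediate
12 | dilithium bis-enolate of 11 | [Li]OC(=C[C@@](C)(CO[Si](C(C)C)(C(C)C)C(C)C)CC=C(O[Li])N1CCOC1=O)N2CCOC2=O | intermediate (not isolated)
13 | 3,3'-{[(1R,2S,3S)-3-methyl-3-[(triisopropylsilyloxy)methyl]cyclobutane-1,2-diyl]dicarbonyl}bis(oxazolidin-2-one) | O=C1OCCN1C(=O)[C@H]2[C@H](C(=O)N3CCOC3=O)C[C@]2(C)CO[Si](C(C)C)(C(C)C)C(C)C | intermediate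
14 | (1R,2S,3S)-N-methoxy-N,3-dimethyl-2-(2-oxooxazolidine-3-carbonyl)-3-[(triisopropylsilyloxy)methyl]cyclobutane-1-carboxamide | O=C1OCCN1C(=O)[C@H]2[C@H](C(=O)N(C)OC)C[C@]2(C)CO[Si](C(C)C)(C(C)C)C(C)C | intermediate
15 | (1R,2S,3S)-2-(hydroxymethyl)-N-methoxy-N,3-dimethyl-3-[(triisopropylsilyloxy)methyl]cyclobutane-1-carboxamide | OC[C@H]2[C@H](C(=O)N(C)OC)C[C@]2(C)CO[Si](C(C)C)(C(C)C)C(C)C | intermediate
16 | (1R,2S,3S)-2-formyl-N-methoxy-N,3-dimethyl-3-[(triisopropylsilyloxy)methyl]cyclobutane-1-carboxamide | O=C[C@H]2[C@H](C(=O)N(C)OC)C[C@]2(C)CO[Si](C(C)C)(C(C)C)C(C)C | intermediate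
17 | (R)-3-bromo-2-methylpropan-1-ol | OC[C@@H](C)CBr | starting material
18 | (R)-(3-hydroxy-2-methylpropyl)triphenylphosphonium bromide | OC[C@@H](C)C[P+](c1ccccc1)(c1ccccc1)c1ccccc1.[Br-] | intermediate
19 | (1R,2S,3S)-2-[(1Z,3S)-4-hydroxy-3-methylbut-1-en-1-yl]-N-methoxy-N,3-dimethyl-3-[(triisopropylsilyloxy)methyl]cyclobutane-1-carboxamide | OC[C@@H](C)/C=C\[C@H]2[C@H](C(=O)N(C)OC)C[C@]2(C)CO[Si](C(C)C)(C(C)C)C(C)C | intermediate
20 | (1R,2S,3S)-2-[(3S)-4-hydroxy-3-methylbutyl]-N-methoxy-N,3-dimethyl-3-[(triisopropylsilyloxy)methyl]cyclobutane-1-carboxamide | OC[C@@H](C)CC[C@H]2[C@H](C(=O)N(C)OC)C[C@]2(C)CO[Si](C(C)C)(C(C)C)C(C)C | intermediate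
21 | (1R,2S,3S)-N-methoxy-N,3-dimethyl-2-[(3S)-3-methyl-4-oxobutyl]-3-[(triisopropylsilyloxy)methyl]cyclobutane-1-carboxamide | O=C[C@@H](C)CC[C@H]2[C@H](C(=O)N(C)OC)C[C@]2(C)CO[Si](C(C)C)(C(C)C)C(C)C | intermediate
22 | (1R,2S,3S)-2-[(3S)-4-hydroxy-3-methylhex-5-en-1-yl]-N-methoxy-N,3-dimethyl-3-[(triisopropylsilyloxy)methyl]cyclobutane-1-carboxamide (C4 epimers) | C=CC(O)[C@@H](C)CC[C@H]2[C@H](C(=O)N(C)OC)C[C@]2(C)CO[Si](C(C)C)(C(C)C)C(C)C | intermediate
23 | 4-methoxybenzyl ether of 22 (C4 epimers) | C=CC(OCc1ccc(OC)cc1)[C@@H](C)CC[C@H]2[C@H](C(=O)N(C)OC)C[C@]2(C)CO[Si](C(C)C)(C(C)C)C(C)C | intermediate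
24 | 1-{(1R,2S,3S)-2-[(3S)-4-(4-methoxybenzyloxy)-3-methylhex-5-en-1-yl]-3-methyl-3-[(triisopropylsilyloxy)methyl]cyclobutyl}ethan-1-one | C=CC(OCc1ccc(OC)cc1)[C@@H](C)CC[C@H]2[C@H](C(C)=O)C[C@]2(C)CO[Si](C(C)C)(C(C)C)C(C)C | intermediate
25 | 1-{(1R,2S,3S)-2-[(3S)-4-(4-methoxybenzyloxy)-3-methylhex-5-en-1-yl]-3-methyl-3-[(triisopropylsilyloxy)methyl]cyclobutyl}ethenyl trifluoromethanesulfonate | C=CC(OCc1ccc(OC)cc1)[C@@H](C)CC[C@H]2[C@H](C(=C)OS(=O)(=O)C(F)(F)F)C[C@]2(C)CO[Si](C(C)C)(C(C)C)C(C)C | intermediate
26 | B-alkyl-9-borabicyclo[3.3.1]nonane from 25 (boron on C2) | C(CC(OCc1ccc(OC)cc1)[C@@H](C)CC[C@H]2[C@H](C(=C)OS(=O)(=O)C(F)(F)F)C[C@]2(C)CO[Si](C(C)C)(C(C)C)C(C)C)B3C4CCCC3CCC4 | intermediate (not isolated)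
27 | (5S,8S,9R,11S)-4-(4-methoxybenzyloxy)-5,11-dimethyl-1-methylidene-11-[(triisopropylsilyloxy)methyl]bicyclo[7.2.0]undecane (C4 epimers) | C=C1CCC(OCc3ccc(OC)cc3)[C@@H](C)CC[C@H]2[C@H]1C[C@]2(C)CO[Si](C(C)C)(C(C)C)C(C)C | intermediate
28 | [(5S,8S,9R,11S)-4-(4-methoxybenzyloxy)-5,11-dimethyl-1-methylidenebicyclo[7.2.0]undecan-11-yl]methanol | C=C1CCC(OCc3ccc(OC)cc3)[C@@H](C)CC[C@H]2[C@H]1C[C@]2(C)CO | intermediate
29 | (5S,8S,9R,11S)-4-(4-methoxybenzyloxy)-5,11-dimethyl-1-methylidenebicyclo[7.2.0]undecane-11-carbaldehyde | C=C1CCC(OCc3ccc(OC)cc3)[C@@H](C)CC[C@H]2[C@H]1C[C@]2(C)C=O | intermediate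
30 | (1S)-1-[(5S,8S,9R,11S)-4-(4-methoxybenzyloxy)-5,11-dimethyl-1-methylidenebicyclo[7.2.0]undecan-11-yl]but-3-en-1-ol | C=C1CCC(OCc3ccc(OC)cc3)[C@@H](C)CC[C@H]2[C@H]1C[C@]2(C)[C@H](CC=C)O | intermediate
31 | methacrylate ester of 30 | C=C1CCC(OCc3ccc(OC)cc3)[C@@H](C)CC[C@H]2[C@H]1C[C@]2(C)[C@H](CC=C)OC(=O)C(C)=C | intermediate
32 | (6S)-6-[(5S,8S,9R,11S)-4-(4-methoxybenzyloxy)-5,11-dimethyl-1-methylidenebicyclo[7.2.0]undecan-11-yl]-3-methyl-5,6-dihydro-2H-pyran-2-one | C=C1CCC(OCc3ccc(OC)cc3)[C@@H](C)CC[C@H]2[C@H]1C[C@]2(C)[C@@H]4CC=C(C)C(=O)O4 | intermediate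
33 | (2Z,5S)-5-[(5S,8S,9R,11S)-4-(4-methoxybenzyloxy)-5,11-dimethyl-1-methylidenebicyclo[7.2.0]undecan-11-yl]-2-methylpent-2-ene-1,5-diol | C=C1CCC(OCc3ccc(OC)cc3)[C@@H](C)CC[C@H]2[C@H]1C[C@]2(C)[C@H](C/C=C(/C)CO)O | intermediate
34 | diacetate of 33 | C=C1CCC(OCc3ccc(OC)cc3)[C@@H](C)CC[C@H]2[C@H]1C[C@]2(C)[C@H](C/C=C(/C)COC(C)=O)OC(C)=O | intermediate
35 | (1S,3Z)-1-[(5S,8S,9R,11S)-4-hydroxy-5,11-dimethyl-1-methylidenebicyclo[7.2.0]undecan-11-yl]-4-methylpent-3-ene-1,5-diyl diacetate (C4 epimers) | C=C1CCC(O)[C@@H](C)CC[C@H]2[C@H]1C[C@]2(C)[C@H](C/C=C(/C)COC(C)=O)OC(C)=O | intermediate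
36 | (1S,3Z)-1-[(5S,8S,9R,11S)-5,11-dimethyl-1-methylidene-4-oxobicyclo[7.2.0]undecan-11-yl]-4-methylpent-3-ene-1,5-diyl diacetate | C=C1CCC(=O)[C@@H](C)CC[C@H]2[C@H]1C[C@]2(C)[C@H](C/C=C(/C)COC(C)=O)OC(C)=O | target

## Step count and least certain steps

Total: 29 steps. Longest linear sequence: 28 steps from 1 (steps 1–11 and 13–29); step 12 is a one-step branch.

**Step 8 (key step).**
- What may go wrong: incomplete double deprotonation, so that a mono-enolate attacks the other imide in a Dieckmann-type condensation; intermolecular coupling, because closing a four-membered ring is slow; α-chlorination of the enolate by the copper salt; and loss of control at C8/C9 relative to C11. For the last, the first remedy is equilibration with DBU, since the wanted isomer (acyl groups trans, C8 acyl beside the smaller methyl) should be the most stable.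
- Fallback: replace the one-electron coupling by a two-stage polar closure in which one α-carbon is made electrophilic. From 11, soft enolisation with one equivalent of Bu2BOTf/i-Pr2NEt and bromination with N-bromosuccinimide should give the mono-α-bromo bis-imide F1 (either α-carbon serves, since the ring bond is the same; drawn for the less hindered C9). Reversible deprotonation with Cs2CO3 in DMF lets the enolate of the unbrominated imide displace bromide in a 4-exo-tet alkylation. DBU equilibration of the two α-centres returns the route at 13. Elimination of HBr is the competing path in this variant.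

**Step 9.**
- What may go wrong: insufficient discrimination between the two imides (double amidation, or transfer of the wrong acyl group), and attack of the aluminium amide on the ring carbonyl of the oxazolidinone, which opens the heterocycle; the acyl group is α-branched and carries no directing hydroxyl.
- Fallback: differentiate the termini before the ring is made, using the fact that ozonolysis already delivers them at different oxidation levels. Step 6 is stopped before the chlorite stage and oxo acid 8 is isolated. Its C7 acid is used to acylate 10 (pivalic mixed anhydride, LiCl), giving the aldehyde imide F2. Pinnick oxidation gives the acid imide F3, and Me3SiCHN2 the methyl ester imide F4. Oxidative coupling of the ester/imide bis-enolate (LiN(i-Pr)2, CuCl2) gives the cyclobutane imide ester F5. LiBH4 reduces the imide faster than the methyl ester and gives the hydroxy ester F6. MeNH(OMe)·HCl with i-PrMgCl converts the ester into the amide and returns the route at 15.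

**Step 20.**
- What may go wrong: intermolecular coupling to dimers in place of the nine-membered ring, protodeboronation or β-hydride elimination of the alkylpalladium intermediate, and hydrolysis of the triflate.
- Fallback: close the same C1–C2 bond by carbonyl addition and remove the extra oxygen afterwards. From 25, 9-BBN then NaBO3 should give the primary alcohol F7, and Dess–Martin oxidation the aldehyde F8. Nozaki–Hiyama–Kishi cyclisation (CrCl2, catalytic NiCl2, DMSO, high dilution; divalent chromium) gives the cyclic allylic alcohol F9. Methyl chloroformate/pyridine gives the carbonate F10. Tsuji reduction (Pd(OAc)2, PBu3, HCO2NH4) delivers hydride to the more substituted allyl terminus C2, restores the exocyclic methylene and returns the route at 27.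

**Step 4.**
- What may go wrong: low facial selectivity or slow addition because of the bulky silyloxymethyl substituent on the β-carbon, which would lower the optical purity of everything downstream.
- Fallback: set C11 by chirality transfer from a carbinol. From 4, Corey–Bakshi–Shibata reduction should give the (S)-allylic alcohol F11. Hydroxyl-directed Simmons–Smith cyclopropanation (Et2Zn, CH2I2) gives the syn cyclopropyl carbinol F12, and Dess–Martin oxidation the cyclopropyl ketone F13. Li/NH3 cleaves the exocyclic cyclopropane bond that overlaps with the carbonyl, leaving the methyl on the face the hydroxyl had occupied, and returns the route at 6.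

## Further compounds

F1 | step 8 | 3,3'-{(4R)-2-bromo-4-methyl-4-[(triisopropylsilyloxy)methyl]hexanedioyl}bis(oxazolidin-2-one) (bromine on C9, epimers at the bromine-bearing carbon) | O=C1OCCN1C(=O)C[C@@](C)(CO[Si](C(C)C)(C(C)C)C(C)C)CC(Br)C(=O)N2CCOC2=O
F2 | step 9 | 3-{(S)-3-methyl-6-oxo-3-[(triisopropylsilyloxy)methyl]hexanoyl}oxazolidin-2-one | O=CCC[C@](C)(CO[Si](C(C)C)(C(C)C)C(C)C)CC(=O)N1CCOC1=O
F3 | step 9 | (S)-4-methyl-6-oxo-6-(2-oxooxazolidin-3-yl)-4-[(triisopropylsilyloxy)methyl]hexanoic acid | OC(=O)CC[C@](C)(CO[Si](C(C)C)(C(C)C)C(C)C)CC(=O)N1CCOC1=O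
F4 | step 9 | methyl (S)-4-methyl-6-oxo-6-(2-oxooxazolidin-3-yl)-4-[(triisopropylsilyloxy)methyl]hexanoate | COC(=O)CC[C@](C)(CO[Si](C(C)C)(C(C)C)C(C)C)CC(=O)N1CCOC1=O
F5 | step 9 | methyl (1R,2S,3S)-3-methyl-2-(2-oxooxazolidine-3-carbonyl)-3-[(triisopropylsilyloxy)methyl]cyclobutane-1-carboxylate | O=C1OCCN1C(=O)[C@H]2[C@H](C(=O)OC)C[C@]2(C)CO[Si](C(C)C)(C(C)C)C(C)C
F6 | step 9 | methyl (1R,2S,3S)-2-(hydroxymethyl)-3-methyl-3-[(triisopropylsilyloxy)methyl]cyclobutane-1-carboxylate | OC[C@H]2[C@H](C(=O)OC)C[C@]2(C)CO[Si](C(C)C)(C(C)C)C(C)C
F7 | step 20 | primary alcohol from hydroboration–oxidation of 25 (hydroxyl on C2) | OCCC(OCc1ccc(OC)cc1)[C@@H](C)CC[C@H]2[C@H](C(=C)OS(=O)(=O)C(F)(F)F)C[C@]2(C)CO[Si](C(C)C)(C(C)C)C(C)C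
F8 | step 20 | C2 aldehyde corresponding to F7 | O=CCC(OCc1ccc(OC)cc1)[C@@H](C)CC[C@H]2[C@H](C(=C)OS(=O)(=O)C(F)(F)F)C[C@]2(C)CO[Si](C(C)C)(C(C)C)C(C)C
F9 | step 20 | (5S,8S,9R,11S)-4-(4-methoxybenzyloxy)-5,11-dimethyl-1-methylidene-11-[(triisopropylsilyloxy)methyl]bicyclo[7.2.0]undecan-2-ol (C2 and C4 epimers) | C=C1C(O)CC(OCc3ccc(OC)cc3)[C@@H](C)CC[C@H]2[C@H]1C[C@]2(C)CO[Si](C(C)C)(C(C)C)C(C)C
F10 | step 20 | methyl carbonate of F9 | C=C1C(OC(=O)OC)CC(OCc3ccc(OC)cc3)[C@@H](C)CC[C@H]2[C@H]1C[C@]2(C)CO[Si](C(C)C)(C(C)C)C(C)C
F11 | step 4 | (S)-3-[(triisopropylsilyloxy)methyl]cyclohex-2-en-1-ol | O[C@@H]1C=C(CO[Si](C(C)C)(C(C)C)C(C)C)CCC1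
F12 | step 4 | (1R,2S,6R)-6-[(triisopropylsilyloxy)methyl]bicyclo[4.1.0]heptan-2-ol (cyclopropane syn to hydroxyl) | O[C@@H]1[C@@H]2C[C@]2(CO[Si](C(C)C)(C(C)C)C(C)C)CCC1
F13 | step 4 | (1R,6R)-6-[(triisopropylsilyloxy)methyl]bicyclo[4.1.0]heptan-2-one | O=C1[C@@H]2C[C@]2(CO[Si](C(C)C)(C(C)C)C(C)C)CCC1
A1 | alternative 1 | bis(tert-butyldimethylsilyl) ether of the target diol (C4 ketone, C1 methylene in place) | C=C1CCC(=O)[C@@H](C)CC[C@H]2[C@H]1C[C@]2(C)[C@H](C/C=C(/C)CO[Si](C)(C)C(C)(C)C)O[Si](C)(C)C(C)(C)C
A2 | alternative 1 | cyclopropanol alkenyl triflate (cyclopropanol carbon is C4, triflate on C1) | OC1(CC1)[C@@H](C)CC[C@H]2[C@H](C(=C)OS(=O)(=O)C(F)(F)F)C[C@]2(C)[C@H](C/C=C(/C)CO[Si](C)(C)C(C)(C)C)O[Si](C)(C)C(C)(C)C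
A3 | alternative 2 | 2-methyl-2-[1-hydroxy-3-(4-methoxybenzyloxy)propyl]cyclobutanone | O=C1CC[C@@]1(C)[C@H](CCOCc2ccc(OC)cc2)O
A4 | alternative 2 | 1-{2-methyl-3-[2-(4-methoxybenzyloxy)ethyl]oxiran-2-yl}cyclopropan-1-ol | OC1(CC1)[C@]2(C)O[C@H]2CCOCc3ccc(OC)cc3
A5 | alternative 3 | methyl trans-2,3-bis(tert-butyldimethylsilyloxymethyl)cyclobutanecarboxylate | CC(C)(C)[Si](C)(C)OC[C@H]2[C@H](CO[Si](C)(C)C(C)(C)C)C[C@@H]2C(=O)OC
A6 | alternative 3 | trans-2-diazo-3,4-bis(tert-butyldimethylsilyloxymethyl)cyclopentan-1-one | O=C1C[C@@H](CO[Si](C)(C)C(C)(C)C)[C@H](CO[Si](C)(C)C(C)(C)C)C1=[N+]=[N-]
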